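## Retrosynthetic overview

1. (−)-3-O-Acetylspectaline ⇐ (−)-spectaline, by O-acetylation with the ring nitrogen protonated.
2. Piperidine ⇐ open-chain N-Cbz δ-amino ketone: Cbz hydrogenolysis, cyclic imine, cis-selective C=N hydrogenation (sets C6); the side-chain alkene is saturated in the same pot.
3. Methyl ketone terminus ⇐ cross-metathesis of a terminal alkene with hex-5-en-2-one.
4. Key C3–C4 bond ⇐ ketone homoenolate (β-metallo ketone released from a cyclopropanol) + N-Cbz-D-alaninal under chelation control (sets C3; C2 comes from D-alanine).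
5. Ring order: a sacrificial cyclopropane (made in step 1 from methyl undec-10-enoate, opened in step 3), then the piperidine (step 5).

Assumption: the target is the free base as drawn; N-Cbz-D-alaninol and TiCl3(OiPr) (stock solution in CH2Cl2) are purchased.

## Route

Step 1
Reactants: 1 methyl undec-10-enoate
Product: 2 1-(dec-9-en-1-yl)cyclopropan-1-ol
Conditions: EtMgBr (2.5 equiv), Ti(OiPr)4 (20 mol%), THF, 0 °C to rt; H2O quench
Reagents that add atoms: ethylmagnesium bromide, CC[Mg]Br
Why: Kulinkovich cyclopropanation, in which the titanacyclopropane from EtMgBr/Ti(OiPr)4 adds twice to the ester carbonyl as a 1,2-dicarbanion; the remote terminal alkene does not exchange into the titanacycle with EtMgBr, and no stereocentre is formed.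

Step 2
Reactants: 3 benzyl N-[(2R)-1-hydroxypropan-2-yl]carbamate (N-Cbz-D-alaninol)
Product: 4 benzyl N-[(2R)-1-oxopropan-2-yl]carbamate (N-Cbz-D-alaninal)
Conditions: TEMPO (1 mol%), NaBr (10 mol%), NaOCl (1.1 equiv), NaHCO3, toluene/EtOAc/H2O, 0 °C; used crude at once
Reagents that add atoms: none
Why: Anelli-type TEMPO/hypochlorite oxidation stops at the aldehyde under buffered biphasic conditions at 0 °C, where N-carbamoyl α-amino aldehydes keep their configuration; the C2 (R) centre is that of D-alanine.

Step 3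
Reactants: 2 1-(dec-9-en-1-yl)cyclopropan-1-ol; 4 benzyl N-[(2R)-1-oxopropan-2-yl]carbamate
Product: 7 benzyl N-[(2R,3R)-3-hydroxy-6-oxohexadec-15-en-2-yl]carbamate, via zinc cyclopropoxide 5 (not isolated), via titanium homoenolate 6 (not isolated)
Conditions: 2 (2.0 equiv), Et2Zn (1.0 equiv), THF, 0 °C to rt; TiCl3(OiPr) (2.0 equiv), CH2Cl2, −40 °C; 4 (1.0 equiv), −40 to 0 °C; aq. Rochelle salt
Reagents that add atoms: none
Why: Proposed new method: strain-driven ring opening of the zinc cyclopropoxide (a known entry to zinc homoenolates) gives a ketone homoenolate with C4 as a d3 nucleophile, which is captured by carbon-to-titanium transmetalation as an internally C=O-chelated alkyltitanium that adds to aldehydes but not to ketones or carbamates; the Lewis-acidic Cl2(iPrO)Ti centre chelates the aldehyde and carbamate oxygens of 4 (Cram-chelate) so that C4 attacks the face bearing H-2, giving the syn (2R,3R) amino alcohol (7 equilibrates with its five-membered lactol, which behaves identically later); the closest known reaction type is the chelation-controlled addition of zinc-derived titanium ester homoenolates (Nakamura–Kuwajima homoaldol) to N-carbamoyl α-amino aldehydes, extended here from ester to ketone homoenolates sourced from a cyclopropanol.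

Step 4
Reactants: 7 benzyl N-[(2R,3R)-3-hydroxy-6-oxohexadec-15-en-2-yl]carbamate; 8 hex-5-en-2-one
Product: 9 benzyl N-[(2R,3R)-3-hydroxy-6,19-dioxoicos-15-en-2-yl]carbamate (E/Z mixture)
Conditions: 8 (5 equiv), Grubbs II (5 mol%), CH2Cl2, 40 °C
Reagents that add atoms: none
Why: Olefin cross-metathesis of two unhindered terminal alkenes, driven to the cross product by excess of the cheap ketone partner and loss of ethene; hydroxyl, carbamate and ketones are tolerated, and the E/Z ratio is irrelevant because the alkene is hydrogenated next.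

Step 5
Reactants: 9 benzyl N-[(2R,3R)-3-hydroxy-6,19-dioxoicos-15-en-2-yl]carbamate
Product: 12 (−)-spectaline [14-[(2S,5R,6R)-5-hydroxy-6-methylpiperidin-2-yl]tetradecan-2-one], via amino diketone 10 (not isolated), via cyclic imine 11 (not isolated)
Conditions: H2 (3 atm), 10% Pd/C, EtOH (0.02 M), rt
Reagents that add atoms: none
Why: Tandem hydrogenation/hydrogenolysis/intramolecular reductive amination: Pd saturates the alkene and removes Cbz, the free amine closes onto the δ-ketone (C6) as a six-membered cyclic imine far faster than it meets the remote methyl ketone, and H2 is delivered to C=N on the ring face opposite the cis C2-methyl and C3-hydroxyl groups, giving the all-cis (6S) piperidine.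

Step 6
Reactants: 12 (−)-spectaline
Product: 13 (−)-3-O-acetylspectaline [(2R,3R,6S)-2-methyl-6-(13-oxotetradecyl)piperidin-3-yl acetate]
Conditions: AcCl (5 equiv), CF3CO2H, 0 °C to rt; then cold sat. aq. NaHCO3, CH2Cl2
Reagents that add atoms: acetyl chloride, CC(Cl)=O
Why: Chemoselective O-acylation under acidic conditions: in CF3CO2H the piperidine nitrogen is fully protonated and inert, so only the C3 hydroxyl is esterified, with no stereocentre touched and the methyl ketone unaffected.

## Compound list

1 | methyl undec-10-enoate | C=CCCCCCCCCC(=O)OC | starting material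
2 | 1-(dec-9-en-1-yl)cyclopropan-1-ol | C=CCCCCCCCCC1(O)CC1 | intermediate
3 | benzyl N-[(2R)-1-hydroxypropan-2-yl]carbamate (N-Cbz-D-alaninol) | OC[C@@H](C)NC(=O)OCc1ccccc1 | starting material
4 | benzyl N-[(2R)-1-oxopropan-2-yl]carbamate (N-Cbz-D-alaninal) | O=C[C@@H](C)NC(=O)OCc1ccccc1 | intermediate
5 | zinc bis[1-(dec-9-en-1-yl)cyclopropan-1-olate] (not isolated) | C=CCCCCCCCCC1(CC1)O[Zn]OC1(CC1)CCCCCCCCC=C | intermediate
6 | dichloro(propan-2-olato)(3-oxotridec-12-en-1-yl)titanium (not isolated) | C=CCCCCCCCCC(=O)CC[Ti](Cl)(Cl)OC(C)C | intermediate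
7 | benzyl N-[(2R,3R)-3-hydroxy-6-oxohexadec-15-en-2-yl]carbamate | C=CCCCCCCCCC(=O)CC[C@@H](O)[C@@H](C)NC(=O)OCc1ccccc1 | intermediate
8 | hex-5-en-2-one | CC(=O)CCC=C | starting material
9 | benzyl N-[(2R,3R)-3-hydroxy-6,19-dioxoicos-15-en-2-yl]carbamate (E/Z mixture, E drawn) | CC(=O)CC/C=C/CCCCCCCCC(=O)CC[C@@H](O)[C@@H](C)NC(=O)OCc1ccccc1 | intermediate
10 | (18R,19R)-19-amino-18-hydroxyicosane-2,15-dione (not isolated) | CC(=O)CCCCCCCCCCCCC(=O)CC[C@@H](O)[C@@H](C)N | intermediate
11 | 14-[(5R,6R)-5-hydroxy-6-methyl-3,4,5,6-tetrahydropyridin-2-yl]tetradecan-2-one (not isolated) | CC(=O)CCCCCCCCCCCCC1=N[C@H](C)[C@H](O)CC1 | intermediate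
12 | (−)-spectaline, 14-[(2S,5R,6R)-5-hydroxy-6-methylpiperidin-2-yl]tetradecan-2-one | CC(=O)CCCCCCCCCCCC[C@H]1CC[C@@H](O)[C@@H](C)N1 | intermediate
13 | (−)-3-O-acetylspectaline, (2R,3R,6S)-2-methyl-6-(13-oxotetradecyl)piperidin-3-yl acetate | CC(=O)CCCCCCCCCCCC[C@H]1CC[C@@H](OC(C)=O)[C@@H](C)N1 | target

## Step count and risks

Total step count: 6. Longest linear sequence: 5 steps (1 → 2 → 7 → 9 → 12 → 13); step 2 is a one-step side branch.

**Step 3 (most likely to fail).** Ketone homoenolates prefer the closed cyclopropoxide form. The zinc alkoxide may hand its oxygen rather than its carbon to titanium and leave an inert titanium cyclopropoxide. An enolised homoenolate may instead attack the aldehyde through the carbinol carbon to give a 1,2-diol. The chelate-controlled diastereoselectivity is also untested for this nucleophile.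

Fallback, setting out from 4 and returning at 7: the homoenolate is moved to the ester level and the side chain is added afterwards as an ordinary Grignard reagent. [(1-Ethoxycyclopropyl)oxy]trimethylsilane and TiCl4 give ethyl 3-(trichlorotitanio)propanoate F1. This adds to 4 under chelation control to give ethyl (4R,5R)-5-{[(benzyloxy)carbonyl]amino}-4-hydroxyhexanoate F2. Lactonisation with catalytic TsOH in toluene gives benzyl N-[(1R)-1-[(2R)-5-oxooxolan-2-yl]ethyl]carbamate F3. Single addition of dec-9-en-1-ylmagnesium bromide F4 (from 10-bromodec-1-ene and Mg; 2.2 equiv, THF, −78 °C) to the lactone then gives 7. Step 1 is no longer needed.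

**Step 5.** Before ring closure the primary amine could condense intermolecularly with the remote methyl ketone, giving oligomers or over-alkylation, and the cis selectivity could suffer at the concentration needed on scale.

Fallback, setting out from 7 and returning at 12: the remote ketone stays masked until the ring is closed. Ketone 8 is ketalised (ethylene glycol, cat. TsOH, Dean–Stark) to 2-(but-3-en-1-yl)-2-methyl-1,3-dioxolane F5. Cross-metathesis of 7 with F5 gives benzyl N-[(2R,3R)-3-hydroxy-18-(2-methyl-1,3-dioxolan-2-yl)-6-oxooctadec-15-en-2-yl]carbamate F6. Hydrogenation over Pd/C in EtOH passes through (2R,3R)-2-amino-3-hydroxy-18-(2-methyl-1,3-dioxolan-2-yl)octadecan-6-one F7 and (2R,3R)-2-methyl-6-[12-(2-methyl-1,3-dioxolan-2-yl)dodecyl]-2,3,4,5-tetrahydropyridin-3-ol F8 to (2R,3R,6S)-2-methyl-6-[12-(2-methyl-1,3-dioxolan-2-yl)dodecyl]piperidin-3-ol F9. Aqueous 1 M HCl in THF, then NaHCO3, releases 12.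

**Step 6.** The axial hydroxyl next to an ammonium centre may acylate slowly, and any free amine (or free-basing for too long) invites N-acetylation or O-to-N acetyl shift.

Fallback, setting out from 9 and returning at 13: the ester is installed while nitrogen is still a carbamate. Ac2O, pyridine and catalytic DMAP convert 9 into (2R,3R)-2-{[(benzyloxy)carbonyl]amino}-6,19-dioxoicos-15-en-3-yl acetate F10. Hydrogenation (H2, Pd/C, EtOH–AcOH 10:1) then runs through (2R,3R)-2-amino-6,19-dioxoicosan-3-yl acetate F11 and (2R,3R)-2-methyl-6-(13-oxotetradecyl)-2,3,4,5-tetrahydropyridin-3-yl acetate F12 directly to 13. The acetic acid keeps the primary amine protonated so that acetyl migration does not compete with ring closure.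

## Further compounds

F1 | step 3 | ethyl 3-(trichlorotitanio)propanoate | CCOC(=O)CC[Ti](Cl)(Cl)Cl
F2 | step 3 | ethyl (4R,5R)-5-{[(benzyloxy)carbonyl]amino}-4-hydroxyhexanoate | CCOC(=O)CC[C@@H](O)[C@@H](C)NC(=O)OCc1ccccc1
F3 | step 3 | benzyl N-[(1R)-1-[(2R)-5-oxooxolan-2-yl]ethyl]carbamate | O=C1CC[C@@H](O1)[C@@H](C)NC(=O)OCc1ccccc1
F4 | step 3 | dec-9-en-1-ylmagnesium bromide | C=CCCCCCCCC[Mg]Br
F5 | step 5 | 2-(but-3-en-1-yl)-2-methyl-1,3-dioxolane | CC1(CCC=C)OCCO1
F6 | step 5 | benzyl N-[(2R,3R)-3-hydroxy-18-(2-methyl-1,3-dioxolan-2-yl)-6-oxooctadec-15-en-2-yl]carbamate | CC1(CC/C=C/CCCCCCCCC(=O)CC[C@@H](O)[C@@H](C)NC(=O)OCc2ccccc2)OCCO1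
F7 | step 5 | (2R,3R)-2-amino-3-hydroxy-18-(2-methyl-1,3-dioxolan-2-yl)octadecan-6-one | CC1(CCCCCCCCCCCCC(=O)CC[C@@H](O)[C@@H](C)N)OCCO1
F8 | step 5 | (2R,3R)-2-methyl-6-[12-(2-methyl-1,3-dioxolan-2-yl)dodecyl]-2,3,4,5-tetrahydropyridin-3-ol | CC1(CCCCCCCCCCCCC2=N[C@H](C)[C@H](O)CC2)OCCO1
F9 | step 5 | (2R,3R,6S)-2-methyl-6-[12-(2-methyl-1,3-dioxolan-2-yl)dodecyl]piperidin-3-ol | CC1(CCCCCCCCCCCC[C@H]2CC[C@@H](O)[C@@H](C)N2)OCCO1
F10 | step 6 | (2R,3R)-2-{[(benzyloxy)carbonyl]amino}-6,19-dioxoicos-15-en-3-yl acetate | CC(=O)CC/C=C/CCCCCCCCC(=O)CC[C@@H](OC(C)=O)[C@@H](C)NC(=O)OCc1ccccc1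
F11 | step 6 | (2R,3R)-2-amino-6,19-dioxoicosan-3-yl acetate | CC(=O)CCCCCCCCCCCCC(=O)CC[C@@H](OC(C)=O)[C@@H](C)N
F12 | step 6 | (2R,3R)-2-methyl-6-(13-oxotetradecyl)-2,3,4,5-tetrahydropyridin-3-yl acetate | CC(=O)CCCCCCCCCCCCC1=N[C@H](C)[C@H](OC(C)=O)CC1
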